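**Retrosynthetic overview**
1. Central CH2 from C=O: the target comes from its 2,2'-dihydroxybenzophenone. The two ortho-OH groups and both guaiacol OH groups come from one chelation-controlled BCl3 cleavage of the tetramethoxy bis(benzyl ether) ketone.
2. Ar–C(=O) bond: Friedel–Crafts acylation of one bibenzyl monomer at C-2 (ring A pattern). The acylating acid is made from the same monomer by lithiation between its two OMe groups (ring B pattern).
3. Key cut, ArCH2–CH2Ar' of the monomer, between two aldehyde carbons: 3,5-dimethoxybenzaldehyde becomes a benzyl-anion equivalent (NH2-hydrazone, Ru catalysis, loss of N2) and adds to the C=O of O-benzylvanillin. This one coupling supplies both bibenzyl bonds of the target.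
4. No ring is formed: all four benzene rings are bought intact.

**Assumption:** the SMILES has no stereocentre, stereogenic double bond or hindered axis, so the target is achiral and there is no enantiomer to select. Carbinols 4 and 12 are racemic and their stereocentres are erased again.

**Step 1**
Reactants: 1 3,5-dimethoxybenzaldehyde; 2 4-(benzyloxy)-3-methoxybenzaldehyde (O-benzylvanillin)
Product: 4 rac-1-[4-(benzyloxy)-3-methoxyphenyl]-2-(3,5-dimethoxyphenyl)ethan-1-ol, via 3,5-dimethoxybenzaldehyde hydrazone 3 (not isolated)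
Conditions: i) 1 (1.3 equiv), N2H4·H2O (1.05 equiv per 1), THF, rt, 1 h; ii) 2 (1.0 equiv), [Ru(p-cymene)Cl2]2 (1 mol %), dmpe (2 mol %), K3PO4 (25 mol %), CsF (75 mol %), THF, 45 °C, 12 h, N2
Reagents that add atoms: none
Why: Ru(II)-catalysed hydrazone carbonyl-umpolung addition (a C–C-forming Wolff–Kishner-type reaction), in which Ru-bound 3 reacts at carbon as a 3,5-dimethoxybenzyl anion with the aldehyde carbon of 2 through a six-membered transition state, irreversible loss of N2 drives the union of two formerly electrophilic CHO carbons, and the new carbinol centre is racemic and is deleted in step 2.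

**Step 2**
Reactants: 4 rac-1-[4-(benzyloxy)-3-methoxyphenyl]-2-(3,5-dimethoxyphenyl)ethan-1-ol
Product: 5 1-(benzyloxy)-4-[2-(3,5-dimethoxyphenyl)ethyl]-2-methoxybenzene (bibenzyl monomer)
Conditions: Et3SiH (4 equiv), TFA (5 equiv), CH2Cl2 (0.05 M), −20 → 0 °C, 1 h
Reagents that add atoms: none
Why: Ionic hydrogenation (Kursanov–Parnes), in which TFA ionises the p-benzyloxybenzylic alcohol to a well-stabilised cation that excess silane in dilute solution traps faster than the dimethoxyarene can, while benzyl and methyl ethers survive and the stereocentre disappears.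

**Step 3** (about half of 5)
Reactants: 5 1-(benzyloxy)-4-[2-(3,5-dimethoxyphenyl)ethyl]-2-methoxybenzene
Product: 7 4-{2-[4-(benzyloxy)-3-methoxyphenyl]ethyl}-2,6-dimethoxybenzoic acid, via 2,6-dimethoxyaryllithium 6 (not isolated)
Conditions: n-BuLi (1.15 equiv), THF, 0 °C → rt, 1.5 h; CO2, −78 °C → rt; 1 M HCl
Reagents that add atoms: carbon dioxide, O=C=O
Why: Directed ortho-metalation, in which the C–H flanked by both OMe groups is by far the most acidic and doubly coordinated site (the remote ArOCH2Ph is deprotonated more slowly with about 1 equiv of base), so carboxylation fixes the ring B pattern.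

**Step 4**
Reactants: 7 4-{2-[4-(benzyloxy)-3-methoxyphenyl]ethyl}-2,6-dimethoxybenzoic acid; 5 1-(benzyloxy)-4-[2-(3,5-dimethoxyphenyl)ethyl]-2-methoxybenzene
Product: 9 (2-{2-[4-(benzyloxy)-3-methoxyphenyl]ethyl}-4,6-dimethoxyphenyl)(4-{2-[4-(benzyloxy)-3-methoxyphenyl]ethyl}-2,6-dimethoxyphenyl)methanone, via aroyl trifluoroacetate 8 (not isolated)
Conditions: 7, (CF3CO)2O (2.5 equiv), CH2Cl2, 0 °C, 30 min; then 5 (1.1 equiv), 0 °C → rt, 12 h; aq. NaHCO3
Reagents that add atoms: none
Why: Friedel–Crafts acylation by the TFAA mixed-anhydride method, in which the linear 2,6-dimethoxybenzoyl cation attacks C-2 of the resorcinol diether ring of 5 (para to one OMe, ortho to the other, C-2 and C-6 being equivalent), the usual site for 5-alkylresorcinol dimethyl ethers, which gives the ring A pattern while the O-benzylguaiacol rings are far less nucleophilic.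

**Step 5**
Reactants: 9 (2-{2-[4-(benzyloxy)-3-methoxyphenyl]ethyl}-4,6-dimethoxyphenyl)(4-{2-[4-(benzyloxy)-3-methoxyphenyl]ethyl}-2,6-dimethoxyphenyl)methanone
Product: 11 {2-hydroxy-6-[2-(4-hydroxy-3-methoxyphenyl)ethyl]-4-methoxyphenyl}{2-hydroxy-4-[2-(4-hydroxy-3-methoxyphenyl)ethyl]-6-methoxyphenyl}methanone, via tetrakis(dichloroboryl) ether 10 (not isolated)
Conditions: BCl3 (1 M in CH2Cl2, 8 equiv), C6HMe5 (6 equiv), CH2Cl2, −78 °C, 1 h, then 0 °C, 2 h; H2O–THF
Reagents that add atoms: none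
Why: Chelation-controlled BCl3 ether cleavage combined with BCl3/pentamethylbenzene debenzylation, in which only OMe groups able to form a six-membered O–B···O=C chelate fall (one per ring, since the first ring B chelate turns the carbonyl oxygen away from the second ring B OMe), the benzyl cations are scavenged by C6HMe5, and the para OMe and guaiacol OMe groups are inert at ≤ 0 °C.

**Step 6**
Reactants: 11 {2-hydroxy-6-[2-(4-hydroxy-3-methoxyphenyl)ethyl]-4-methoxyphenyl}{2-hydroxy-4-[2-(4-hydroxy-3-methoxyphenyl)ethyl]-6-methoxyphenyl}methanone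
Product: 13 2-({2-hydroxy-4-[2-(4-hydroxy-3-methoxyphenyl)ethyl]-6-methoxyphenyl}methyl)-3-[2-(4-hydroxy-3-methoxyphenyl)ethyl]-5-methoxyphenol (CNP0079001.0), via benzhydrol 12 (not isolated)
Conditions: Et3SiH (8 equiv), TFA–CH2Cl2 (1:4), 0 °C → rt, 4 h
Reagents that add atoms: none
Why: Ionic hydrogenation of an electron-rich diaryl ketone, in which protonation gives a stabilised hydroxydiarylcarbenium ion, hydride transfer gives 12, and 12 ionises at once to an o-quinone-methide-like cation that takes up a second hydride irreversibly, so no stereocentre remains and phenols and aryl methyl ethers are untouched.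

**Compound list**
1 | 3,5-dimethoxybenzaldehyde | COc1cc(C=O)cc(OC)c1 | starting material
2 | 4-(benzyloxy)-3-methoxybenzaldehyde (O-benzylvanillin) | COc1cc(C=O)ccc1OCc1ccccc1 | starting material
3 | (E)-(3,5-dimethoxybenzylidene)hydrazine (NH2-hydrazone of 1) | COc1cc(/C=N/N)cc(OC)c1 | intermediate (not isolated)
4 | rac-1-[4-(benzyloxy)-3-methoxyphenyl]-2-(3,5-dimethoxyphenyl)ethan-1-ol | COc1cc(CC(O)c2ccc(OCc3ccccc3)c(OC)c2)cc(OC)c1 | intermediate
5 | 1-(benzyloxy)-4-[2-(3,5-dimethoxyphenyl)ethyl]-2-methoxybenzene | COc1cc(CCc2ccc(OCc3ccccc3)c(OC)c2)cc(OC)c1 | intermediate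
6 | (4-{2-[4-(benzyloxy)-3-methoxyphenyl]ethyl}-2,6-dimethoxyphenyl)lithium | [Li]c1c(OC)cc(CCc2ccc(OCc3ccccc3)c(OC)c2)cc1OC | intermediate (not isolated)
7 | 4-{2-[4-(benzyloxy)-3-methoxyphenyl]ethyl}-2,6-dimethoxybenzoic acid | COc1cc(CCc2ccc(OCc3ccccc3)c(OC)c2)cc(OC)c1C(=O)O | intermediate
8 | 4-{2-[4-(benzyloxy)-3-methoxyphenyl]ethyl}-2,6-dimethoxybenzoic trifluoroacetic anhydride | COc1cc(CCc2ccc(OCc3ccccc3)c(OC)c2)cc(OC)c1C(=O)OC(=O)C(F)(F)F | intermediate (not isolated)
9 | (2-{2-[4-(benzyloxy)-3-methoxyphenyl]ethyl}-4,6-dimethoxyphenyl)(4-{2-[4-(benzyloxy)-3-methoxyphenyl]ethyl}-2,6-dimethoxyphenyl)methanone | COc1cc(OC)c(C(=O)c2c(OC)cc(CCc3ccc(OCc4ccccc4)c(OC)c3)cc2OC)c(CCc2ccc(OCc3ccccc3)c(OC)c2)c1 | intermediate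
10 | tetrakis(O-dichloroboryl) derivative of 11 (drawn without the C=O→B dative bonds) | COc1cc(OB(Cl)Cl)c(C(=O)c2c(OB(Cl)Cl)cc(CCc3ccc(OB(Cl)Cl)c(OC)c3)cc2OC)c(CCc2ccc(OB(Cl)Cl)c(OC)c2)c1 | intermediate (not isolated)
11 | {2-hydroxy-6-[2-(4-hydroxy-3-methoxyphenyl)ethyl]-4-methoxyphenyl}{2-hydroxy-4-[2-(4-hydroxy-3-methoxyphenyl)ethyl]-6-methoxyphenyl}methanone | COc1cc(O)c(C(=O)c2c(O)cc(CCc3ccc(O)c(OC)c3)cc2OC)c(CCc2ccc(O)c(OC)c2)c1 | intermediate
12 | rac-{2-hydroxy-6-[2-(4-hydroxy-3-methoxyphenyl)ethyl]-4-methoxyphenyl}{2-hydroxy-4-[2-(4-hydroxy-3-methoxyphenyl)ethyl]-6-methoxyphenyl}methanol | COc1cc(O)c(C(O)c2c(O)cc(CCc3ccc(O)c(OC)c3)cc2OC)c(CCc2ccc(O)c(OC)c2)c1 | intermediate (not isolated)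
13 | 2-({2-hydroxy-4-[2-(4-hydroxy-3-methoxyphenyl)ethyl]-6-methoxyphenyl}methyl)-3-[2-(4-hydroxy-3-methoxyphenyl)ethyl]-5-methoxyphenol | COc1cc(O)c(Cc2c(O)cc(CCc3ccc(O)c(OC)c3)cc2OC)c(CCc2ccc(O)c(OC)c2)c1 | target

**Total step count:** 6.
**Longest linear sequence:** 6 (1 → 4 → 5 → 7 → 9 → 11 → 13; 5 enters twice, in steps 3 and 4).

**Three steps most likely to fail**

**Step 1.** Azine formation, hydrazone exchange between 3 and the electron-rich aldehyde 2, or plain Wolff–Kishner reduction of 3 may outrun C–C bond formation. The fallback sets out from 2 and comes back at 5. It replaces the catalytic benzyl-anion equivalent by a stoichiometric acyl-anion equivalent (Corey–Seebach). Compound 2 with propane-1,3-dithiol and BF3·OEt2 in CH2Cl2 gives 2-[4-(benzyloxy)-3-methoxyphenyl]-1,3-dithiane F1. n-BuLi in THF at −78 to −30 °C gives {2-[4-(benzyloxy)-3-methoxyphenyl]-1,3-dithian-2-yl}lithium F2. This is alkylated with commercial 3,5-dimethoxybenzyl bromide to 2-[4-(benzyloxy)-3-methoxyphenyl]-2-[(3,5-dimethoxyphenyl)methyl]-1,3-dithiane F3. Nickel boride (NiCl2·6H2O, NaBH4, MeOH–THF, 0 °C) removes the sulfur without touching the benzyl ether and gives 5, so step 2 is skipped.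

**Step 5.** Four ether cleavages run in one flask. The second chelate may form incompletely, a guaiacol OMe next to ArOBCl2 may be lost, or the electron-rich rings may be C-benzylated. The fallback sets out from 9 and comes back at 11, and it separates the two kinds of cleavage. MgI2·OEt2 (toluene–Et2O, 80 °C) acts only where a carbonyl chelate can form. It gives (2-{2-[4-(benzyloxy)-3-methoxyphenyl]ethyl}-6-hydroxy-4-methoxyphenyl)(4-{2-[4-(benzyloxy)-3-methoxyphenyl]ethyl}-2-hydroxy-6-methoxyphenyl)methanone F4 with both benzyl ethers intact. Neutral hydrogenolysis (H2, 1 atm, Pd/C, EtOAc–EtOH, rt) then frees the two guaiacol OH groups without any benzyl cation and gives 11.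

**Step 6.** The hindered, doubly hydrogen-bonded ketone may resist reduction. In acid the diarylmethyl cation can also close onto C-6 of the neighbouring guaiacol ring (seven-membered dibenzosuberane), or the product can transbenzylate. The fallback sets out from 11 and comes back at 13 without any acid. NaBH4 (excess, THF–EtOH, 0 °C → rt) gives benzhydrol 12, which is now isolated. Its doubly benzylic C–O bond is cleaved by catalytic hydrogenolysis (H2, Pd/C, EtOH, 40 °C). This makes no compound outside the list (F0).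

**Further compounds**
F1 | step 1 | 2-[4-(benzyloxy)-3-methoxyphenyl]-1,3-dithiane | COc1cc(C2SCCCS2)ccc1OCc1ccccc1
F2 | step 1 | {2-[4-(benzyloxy)-3-methoxyphenyl]-1,3-dithian-2-yl}lithium | [Li]C1(c2ccc(OCc3ccccc3)c(OC)c2)SCCCS1
F3 | step 1 | 2-[4-(benzyloxy)-3-methoxyphenyl]-2-[(3,5-dimethoxyphenyl)methyl]-1,3-dithiane | COc1cc(CC2(c3ccc(OCc4ccccc4)c(OC)c3)SCCCS2)cc(OC)c1
F4 | step 5 | (2-{2-[4-(benzyloxy)-3-methoxyphenyl]ethyl}-6-hydroxy-4-methoxyphenyl)(4-{2-[4-(benzyloxy)-3-methoxyphenyl]ethyl}-2-hydroxy-6-methoxyphenyl)methanone | COc1cc(O)c(C(=O)c2c(O)cc(CCc3ccc(OCc4ccccc4)c(OC)c3)cc2OC)c(CCc2ccc(OCc3ccccc3)c(OC)c2)c1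
F0 | step 6 | none | none
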